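**Plan**
- Retrosynthesis: the C8–O bond is cut first (back to a C8 aldehyde through its aryl formate), then the C8–CHO bond, the O1–C2 bond of the pyrone, the C2–C3 bond and the C4–C4a bond.
- Forward: 3,4,5-trimethoxyphenol (ring A) is C-acetylated, the ketone enolate is aroylated with 3,4,5-trimethoxybenzoyl chloride (ring B and C2), and acid closes ring C by O1–C2 bond formation with loss of water.
- Feature used: C8 is the only unsubstituted carbon of ring A, ortho to O1 and to the C7 methoxyl and para to the C5 methoxyl, and its oxygen is the one ring A oxygen that is not methylated.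
- That oxygen is therefore introduced last, by formylation of C8 and peracid-induced migration of C8 from the formyl carbon to oxygen; methanolysis of the formate then frees the hydroxyl without touching the six methyl ethers.
- Stereochemistry: the target has no stereocentre and no stereogenic double bond, so nothing has to be controlled.

Key step: step 5

Remark on the chemistry: diketone 5 is drawn as the diketo tautomer although it should exist largely as its enol; intermediates 7 and 9 each carry one transient stereocentre, should form as racemates and lose it in the same flask.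

Step 1
Reactants: 1 3,4,5-trimethoxyphenol
Product: 3 1-(6-hydroxy-2,3,4-trimethoxyphenyl)ethan-1-one, via difluoroboron chelate 2 (not isolated)
Conditions: Ac2O (2 equiv), BF3·OEt2 (3 equiv), 0 → 70 °C; then MeOH–H2O, reflux
Reagents that add atoms: acetic anhydride, CC(=O)OC(C)=O
Why: Friedel–Crafts C-acetylation (directly or by O-acetylation and Fries shift) can only go ortho to the hydroxyl, since the para carbon carries a methoxyl and the two ortho carbons are equivalent by symmetry; the ketone should be held as chelate 2 until the aqueous methanol hydrolyses it.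

Step 2
Reactants: 3 1-(6-hydroxy-2,3,4-trimethoxyphenyl)ethan-1-one; 4 3,4,5-trimethoxybenzoyl chloride
Product: 5 1-(6-hydroxy-2,3,4-trimethoxyphenyl)-3-(3,4,5-trimethoxyphenyl)propane-1,3-dione
Conditions: LiN(SiMe3)2 (4 equiv), THF, −78 → −10 °C; then 4 (1.0 equiv), −78 °C → rt; aq. HCl
Reagents that add atoms: none
Why: Claisen-type C-aroylation of the phenoxide–enolate dianion (the one-flask variant of the Baker–Venkataraman route) should place the aroyl group on the enolate carbon, and the excess base should hold the diketone as its enolate so that it is not acylated a second time.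

Step 3
Reactants: 5 1-(6-hydroxy-2,3,4-trimethoxyphenyl)-3-(3,4,5-trimethoxyphenyl)propane-1,3-dione
Product: 6 5,6,7-trimethoxy-2-(3,4,5-trimethoxyphenyl)-4H-chromen-4-one
Conditions: H2SO4 (cat.), AcOH, 95 °C
Reagents that add atoms: none
Why: acid-catalysed cyclodehydration of an o-hydroxydibenzoylmethane (classical flavone ring closure) should form the O1–C2 bond and expel water, and brief heating with catalytic acid should leave the C5 methyl ether peri to the carbonyl intact.

Step 4
Reactants: 6 5,6,7-trimethoxy-2-(3,4,5-trimethoxyphenyl)-4H-chromen-4-one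
Product: 8 5,6,7-trimethoxy-4-oxo-2-(3,4,5-trimethoxyphenyl)-4H-chromene-8-carbaldehyde, via C8 chloro(methoxy)methyl flavone 7 (not isolated)
Conditions: Cl2CHOMe (3 equiv), AgOSO2CF3 (3 equiv), CH2Cl2, −78 → 0 °C; then H2O, 0 °C
Reagents that add atoms: dichloromethyl methyl ether, COC(Cl)Cl; water, O
Why: Rieche formylation (Friedel–Crafts-type substitution by the chloro(methoxy)carbenium ion) should occur at C8, the only free ring A carbon, which is activated by O1 and the C7 methoxyl (ortho) and the C5 methoxyl (para) and is meta to the carbonyl-bearing C4a, whereas C3 and C2'/C6' of ring B are conjugated to the electron-poor pyrone; water then hydrolyses chloro ether 7 to the aldehyde.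

Step 5
Reactants: 8 5,6,7-trimethoxy-4-oxo-2-(3,4,5-trimethoxyphenyl)-4H-chromene-8-carbaldehyde
Product: 10 5,6,7-trimethoxy-4-oxo-2-(3,4,5-trimethoxyphenyl)-4H-chromen-8-yl formate, via Criegee peroxyhemiacetal 9 (not isolated)
Conditions: mCPBA (1.5 equiv), CH2Cl2, 0 °C → rt
Reagents that add atoms: meta-chloroperbenzoic acid (mCPBA), O=C(OO)c1cccc(Cl)c1
Why: mCPBA adds to the C8 aldehyde carbonyl to give the tetrahedral Criegee adduct 9, and ring A carbon C8 then shifts from the formyl carbon to the adjacent peroxide oxygen as 3-chlorobenzoate departs, so the C8–O bond appears as the aryl formate. The closest known reaction type is the Dakin (Baeyer–Villiger) oxidation of ortho- and para-alkoxybenzaldehydes to phenol formates with peracids. No ring is closed and no stereocentre is set; the hemiperacetal carbon of 9 forms as a racemate and ends as the achiral formyl carbon. Aryl migration must outrun hydride migration, which would give the C8 carboxylic acid, and this is secured by the lone pairs of O1 and the C7 methoxyl ortho to C8 and of the C5 methoxyl para to it, which stabilise positive charge on the migrating carbon. The peracid must also spare the rest of the molecule, which is secured by the electron-poor C2=C3 bond of the pyrone and by the new oxygen emerging acylated, so that ring A is not carried on to a quinone.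

Step 6
Reactants: 10 5,6,7-trimethoxy-4-oxo-2-(3,4,5-trimethoxyphenyl)-4H-chromen-8-yl formate
Product: 11 8-hydroxy-5,6,7-trimethoxy-2-(3,4,5-trimethoxyphenyl)-4H-chromen-4-one (8-hydroxy-5,6,7,3',4',5'-hexamethoxyflavone)
Conditions: K2CO3 (0.3 equiv), MeOH, 0 °C → rt, argon; then dil. HCl
Reagents that add atoms: none
Why: base-catalysed transesterification (methanolysis) should remove the aryl formate, by far the most labile group present, while the methyl ethers and the pyrone are inert to cold carbonate in methanol and argon protects the electron-rich phenolate from air.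

**Compound list**
1 | 3,4,5-trimethoxyphenol | COc1cc(O)cc(OC)c1OC | starting material
2 | O,O-difluoroboron chelate of ketone 3 (BF2 bridging the phenol oxygen and the acetyl oxygen in a six-membered ring; formed in the flask) | CC1=[O+][B-](F)(F)Oc2cc(OC)c(OC)c(OC)c12 | intermediate
3 | 1-(6-hydroxy-2,3,4-trimethoxyphenyl)ethan-1-one (2'-hydroxy-4',5',6'-trimethoxyacetophenone) | CC(=O)c1c(O)cc(OC)c(OC)c1OC | intermediate
4 | 3,4,5-trimethoxybenzoyl chloride | COc1cc(C(Cl)=O)cc(OC)c1OC | starting material
5 | 1-(6-hydroxy-2,3,4-trimethoxyphenyl)-3-(3,4,5-trimethoxyphenyl)propane-1,3-dione | COc1cc(C(=O)CC(=O)c2c(O)cc(OC)c(OC)c2OC)cc(OC)c1OC | intermediate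
6 | 5,6,7-trimethoxy-2-(3,4,5-trimethoxyphenyl)-4H-chromen-4-one (5,6,7,3',4',5'-hexamethoxyflavone) | COc1cc(-c2cc(=O)c3c(OC)c(OC)c(OC)cc3o2)cc(OC)c1OC | intermediate
7 | 8-[chloro(methoxy)methyl]-5,6,7-trimethoxy-2-(3,4,5-trimethoxyphenyl)-4H-chromen-4-one (racemic; formed in the flask) | COc1cc(-c2cc(=O)c3c(OC)c(OC)c(OC)c(C(Cl)OC)c3o2)cc(OC)c1OC | intermediate
8 | 5,6,7-trimethoxy-4-oxo-2-(3,4,5-trimethoxyphenyl)-4H-chromene-8-carbaldehyde | COc1cc(-c2cc(=O)c3c(OC)c(OC)c(OC)c(C=O)c3o2)cc(OC)c1OC | intermediate
9 | hydroxy[5,6,7-trimethoxy-4-oxo-2-(3,4,5-trimethoxyphenyl)-4H-chromen-8-yl]methyl 3-chlorobenzenecarboperoxoate (Criegee adduct; racemic; formed in the flask) | COc1cc(-c2cc(=O)c3c(OC)c(OC)c(OC)c(C(O)OOC(=O)c4cccc(Cl)c4)c3o2)cc(OC)c1OC | intermediate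
10 | 5,6,7-trimethoxy-4-oxo-2-(3,4,5-trimethoxyphenyl)-4H-chromen-8-yl formate | COc1cc(-c2cc(=O)c3c(OC)c(OC)c(OC)c(OC=O)c3o2)cc(OC)c1OC | intermediate
11 | 8-hydroxy-5,6,7-trimethoxy-2-(3,4,5-trimethoxyphenyl)-4H-chromen-4-one | COc1cc(-c2cc(=O)c3c(OC)c(OC)c(OC)c(O)c3o2)cc(OC)c1OC | target

Total step count: 6
Longest linear sequence: 6 steps (1 → 3 → 5 → 6 → 8 → 10 → 11)

**Steps most likely to fail**

Step 4 (C8 formylation). The substitution may stall once the acid released ties up the basic pyrone carbonyl, or the electrophile may also attack C2'/C6' of ring B, so that conversion is incomplete or regioisomers form. Fallback: setting out from flavone 6, N-bromosuccinimide in MeCN at room temperature, a milder electrophile that releases no strong acid, should brominate the one free ring A position to give 8-bromo-5,6,7-trimethoxy-2-(3,4,5-trimethoxyphenyl)-4H-chromen-4-one F1. Palladium-catalysed reductive carbonylation of the aryl bromide (PdCl2(PPh3)2, CO 1 atm, HCO2Na, DMF, 100 °C) should then give aldehyde 8, where the route is rejoined.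

Step 5 (key step). Hydride instead of aryl migration in adduct 9 would divert material to the C8 carboxylic acid, and premature loss of the formyl group would expose the electron-rich phenol to further oxidation towards a 5,8-quinone. Fallback: setting out from flavone 6, N-iodosuccinimide with catalytic CF3CO2H in MeCN should give 8-iodo-5,6,7-trimethoxy-2-(3,4,5-trimethoxyphenyl)-4H-chromen-4-one F2. Miyaura borylation (bis(pinacolato)diboron, PdCl2(dppf) with dppf = 1,1'-bis(diphenylphosphino)ferrocene, KOAc, dioxane, 85 °C) should give 5,6,7-trimethoxy-8-(4,4,5,5-tetramethyl-1,3,2-dioxaborolan-2-yl)-2-(3,4,5-trimethoxyphenyl)-4H-chromen-4-one F3. Oxidation with NaBO3·4H2O in THF–H2O at room temperature, in which C8 migrates from boron to oxygen, should give the phenol directly, so the route is rejoined at target 11.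

Step 2 (C-aroylation). Acylation at the phenoxide oxygen in place of the enolate carbon, or a second aroylation of the diketone enolate, would lower the return of diketone and lead to 3-aroylated material on cyclisation. Fallback: setting out from ketone 3, acylation with chloride 4 in pyridine with catalytic 4-(dimethylamino)pyridine at room temperature should give 2-acetyl-3,4,5-trimethoxyphenyl 3,4,5-trimethoxybenzoate F4. Baker–Venkataraman rearrangement (KOH, pyridine, 50 °C; then aq. AcOH) should move the aroyl group from oxygen to carbon and give diketone 5, where the route is rejoined.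

**Further compounds**
F1 | step 4 | 8-bromo-5,6,7-trimethoxy-2-(3,4,5-trimethoxyphenyl)-4H-chromen-4-one | COc1cc(-c2cc(=O)c3c(OC)c(OC)c(OC)c(Br)c3o2)cc(OC)c1OC
F2 | step 5 | 8-iodo-5,6,7-trimethoxy-2-(3,4,5-trimethoxyphenyl)-4H-chromen-4-one | COc1cc(-c2cc(=O)c3c(OC)c(OC)c(OC)c(I)c3o2)cc(OC)c1OC
F3 | step 5 | 5,6,7-trimethoxy-8-(4,4,5,5-tetramethyl-1,3,2-dioxaborolan-2-yl)-2-(3,4,5-trimethoxyphenyl)-4H-chromen-4-one | COc1cc(-c2cc(=O)c3c(OC)c(OC)c(OC)c(B4OC(C)(C)C(C)(C)O4)c3o2)cc(OC)c1OC
F4 | step 2 | 2-acetyl-3,4,5-trimethoxyphenyl 3,4,5-trimethoxybenzoate | CC(=O)c1c(OC(=O)c2cc(OC)c(OC)c(OC)c2)cc(OC)c(OC)c1OC
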